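Readings and results are calculated on assumed constants, noise included.

G is the product we count, so we begin with how much of it each spent portion of X leaves behind.

| setting | noon | autumn | violet | blue | green | teal |
|---|---|---|---|---|---|---|
| X | 0.050 M | 0.050 M | 0.050 M | 0.050 M | 0.050 M | 0.050 M |
| L | 0.18 mM | 4.3 mM | 0.20 mM | 0.50 mM | 1.5 mM | 5.0 mM |
| remark | run made earlier | run made earlier |  |  |  |  |
| time |  |  | 6.0 min | 6.0 min | 6.0 min | 6.0 min |

| run | time / min | G / % | X / % |
|---|---|---|---|
| noon | 1.00 | 2 | 100 |
| noon | 2.00 | 2 | 100 |
| noon | 3.00 | 1 | 97 |
| noon | 4.00 | 1 | 92 |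
| noon | 5.00 | 5 | 93 |
| noon | 6.00 | 4 | 91 |
| autumn | 0.417 | 2 | 100 |
| autumn | 1.33 | 3 | 94 |
| autumn | 2.00 | 7 | 86 |
| autumn | 3.00 | 16 | 64 |
| autumn | 5.00 | 20 | 24 |
| autumn | 6.00 | 21 | 16 |

(standard deviation of a reading: 1.5 percentage points)

- "hardly changes" means that all values lie within two and a half points (for a concentration: within two and a half percent of the largest)

1. amount of G at the end, in percent of the X charged for violet, blue, green, teal, in this order
2. the course of these numbers from the first flask to the last (falls, then rises / rises all the way / rises, then falls / hardly changes / falls all the way)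

At 3.00 min the autumn run holds G 16 % with X 64 % left, which gives 0.444: G divided by the fraction of X spent is the share, or selectivity, and we carry it.

We treat the loss of G as a correction to this share and assume that, at 6.0 min, each mM of L multiplies the X left by a fixed factor. Noon's factor spends X faster per mM than autumn's, so the two runs give the two edges of the bracket for green.

From above, noon's factor with no loss gives 24.2 %. From below, we start from autumn's factor, which gives 21.0 %, and then subtract a deficit. At 6.00 min autumn holds G 21 % where the share promises 37.3 %, a deficit of 16 percentage points. Scaled by L, as for a pseudo-first-order loss, this becomes 5.7 points for green, and the lower edge falls to 15.3 %. Green should reach autumn's G later, so, as a guess, we divide the allowance by 2, which lifts the edge to 18.1 %.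

For teal, autumn's factor with the whole allowance, not divided, gives 20.2 %, which is inside green's bracket, so we lean towards a top in the row without being able to prove it.

The forecast reads 4 %, 8 %, 16 %, 21 %, a course that rises all the way, because “G rises with L and flattens towards a plateau”. Its green value lies below our bracket.

The flasks give 5.02 %, 11.0 %, 21.4 %, 17.5 %: rises, then falls, with the turn at 2.4 mM of L. Green's value stands above the lower edge of our bracket and below the upper one.

    G ⇌ J (K = 1.10, k = 0.0730 s⁻¹)
    X + D → Z + G (k = 0.130 M⁻¹ s⁻¹)
    D + G → D + E (k = 9.10 M⁻¹ s⁻¹)
    X + Z → G + Z, rate k4*[Z]*[X] (k = 7.90 M⁻¹ s⁻¹)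
    L ⇌ D (K = 0.830, k = 0.00390 s⁻¹)

Green ends with X 47.1 %, so the share promises 23.5 %, which is 2.1 points above its G. Teal ends with X 12.2 %, so the share promises 39.0 %, which is 21 points above its G. In a teal flask lacking the step D + G → D + E, G ends at 42.3 %.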